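The route rests on cutting the C3'–C1'' bond, so that the prenyl group is attached last, to the fully unprotected polyphenol. An aromatic prenyltransferase should alkylate C3' of ring A, the aromatic CH flanked by the 2'- and 4'-hydroxyls of the resorcinol aryl ketone, with dimethylallyl diphosphate in neutral buffer and so deliver the target in one operation. The precursor is the desprenyl (R)-pentahydroxy α-hydroxydihydrochalcone. Its only stereocentre, the C2 carbinol, is carried over from (R)-danshensu; ring A is attached by adding 2,4-bis(benzyloxy)phenyllithium to the silylated danshensu Weinreb amide, and the protecting groups are removed by buffered fluoride and neutral hydrogenolysis.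

Key step: step 9

Assumption: danshensu is used as the free acid (the sodium salt would need one more equivalent of acid in step 1), and the recombinant prenyltransferase is treated as a catalyst whose expression is not counted as a synthetic step.

Step 1
Reactants: 1 danshensu, (R)-3-(3,4-dihydroxyphenyl)-2-hydroxypropanoic acid
Product: 2 methyl (R)-3-(3,4-dihydroxyphenyl)-2-hydroxypropanoate
Conditions: MeOH, H2SO4 (cat.), 50 °C, N2
Reagents that add atoms: methanol, CO
Why: Fischer esterification of the α-hydroxy acid in acidic methanol does not involve the C2 stereocentre and leaves the catechol intact under nitrogen.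

Step 2
Reactants: 2 methyl (R)-3-(3,4-dihydroxyphenyl)-2-hydroxypropanoate
Product: 3 methyl (R)-2-[(tert-butyldimethylsilyl)oxy]-3-{3,4-bis[(tert-butyldimethylsilyl)oxy]phenyl}propanoate
Conditions: TBSCl (3.5 equiv), imidazole (7 equiv), DMF, 0 °C to rt
Reagents that add atoms: tert-butyldimethylsilyl chloride, CC(C)(C)[Si](C)(C)Cl
Why: Silyl ether formation under imidazole catalysis masks both phenols and the secondary alcohol in one operation, without a base strong enough to epimerise C2.

Step 3
Reactants: 3 methyl (R)-2-[(tert-butyldimethylsilyl)oxy]-3-{3,4-bis[(tert-butyldimethylsilyl)oxy]phenyl}propanoate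
Product: 4 (R)-2-[(tert-butyldimethylsilyl)oxy]-3-{3,4-bis[(tert-butyldimethylsilyl)oxy]phenyl}-N-methoxy-N-methylpropanamide
Conditions: MeNH(OMe)·HCl (3 equiv), i-PrMgCl (6 equiv), THF, −20 to 0 °C
Reagents that add atoms: N,O-dimethylhydroxylamine hydrochloride, CNOC.Cl
Why: Aminolysis of the ester by the chloromagnesium amide of N,O-dimethylhydroxylamine (Weinreb amide formation) is routine for α-silyloxy esters and should proceed at low temperature without epimerisation or loss of the aryl silyl ethers.

Step 4
Reactants: 5 4-bromoresorcinol (4-bromobenzene-1,3-diol)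
Product: 6 2,4-bis(benzyloxy)-1-bromobenzene
Conditions: BnBr (2.3 equiv), K2CO3 (3 equiv), DMF, 60 °C
Reagents that add atoms: benzyl bromide, BrCc1ccccc1
Why: Williamson ether synthesis on both phenols gives an aryl bromide whose benzyl ethers tolerate organolithium chemistry and can later be removed under neutral conditions.

Step 5
Reactants: 6 2,4-bis(benzyloxy)-1-bromobenzene; 4 (R)-2-[(tert-butyldimethylsilyl)oxy]-3-{3,4-bis[(tert-butyldimethylsilyl)oxy]phenyl}-N-methoxy-N-methylpropanamide
Product: 9 (R)-1-[2,4-bis(benzyloxy)phenyl]-2-[(tert-butyldimethylsilyl)oxy]-3-{3,4-bis[(tert-butyldimethylsilyl)oxy]phenyl}propan-1-one, via 2,4-bis(benzyloxy)phenyllithium 7 (not isolated), via lithium hemiaminal adduct 8 (not isolated)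
Conditions: 6 (1.3 equiv), n-BuLi (1.25 equiv), THF, −78 °C; then 4 (1.0 equiv), −78 to −30 °C; aq. NH4Cl
Reagents that add atoms: none
Why: Bromine–lithium exchange followed by Weinreb ketone synthesis, in which the aryllithium adds once because the N-methoxy chelate 8 persists until the quench, while the silyloxy-bearing C2 should not be enolised at −78 °C.

Step 6
Reactants: 9 (R)-1-[2,4-bis(benzyloxy)phenyl]-2-[(tert-butyldimethylsilyl)oxy]-3-{3,4-bis[(tert-butyldimethylsilyl)oxy]phenyl}propan-1-one
Product: 10 (R)-1-[2,4-bis(benzyloxy)phenyl]-3-(3,4-dihydroxyphenyl)-2-hydroxypropan-1-one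
Conditions: HF·pyridine, pyridine, THF, 0 °C to rt; pH 7 phosphate buffer work-up
Reagents that add atoms: none
Why: Fluoride-mediated desilylation in a pyridine-buffered, slightly acidic medium should free the catechol and the carbinol without the alkoxide or phenoxide conditions that could epimerise the α-ketol.

Step 7
Reactants: 10 (R)-1-[2,4-bis(benzyloxy)phenyl]-3-(3,4-dihydroxyphenyl)-2-hydroxypropan-1-one
Product: 11 (R)-1-(2,4-dihydroxyphenyl)-3-(3,4-dihydroxyphenyl)-2-hydroxypropan-1-one
Conditions: H2 (1 atm), 10% Pd/C, EtOAc/MeOH, rt; filtration under argon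
Reagents that add atoms: none
Why: Catalytic hydrogenolysis of the two aryl benzyl ethers is neutral, so the C2 stereocentre is preserved, and the electron-rich 2,4-dioxygenated aryl ketone should be reduced far more slowly than the ethers are cleaved.

Step 8
Reactants: 12 prenyl bromide (1-bromo-3-methylbut-2-ene)
Product: 13 dimethylallyl diphosphate (isolated and used as its triammonium salt; free-acid formula given in the list)
Conditions: (n-Bu4N)3HP2O7 (2 equiv), MeCN, rt; sulfonic acid cation-exchange resin (NH4+ form), aq. NH4HCO3/i-PrOH; lyophilisation; cellulose chromatography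
Reagents that add atoms: tris(tetra-n-butylammonium) hydrogen diphosphate, CCCC[N+](CCCC)(CCCC)CCCC.CCCC[N+](CCCC)(CCCC)CCCC.CCCC[N+](CCCC)(CCCC)CCCC.OP(=O)([O-])OP(=O)([O-])[O-]
Why: SN2 displacement of the primary allylic bromide by the diphosphate trianion in acetonitrile is the standard synthesis of allylic diphosphates and should give the regular, primary diphosphate, which is then exchanged to the ammonium salt for use in buffer.

Step 9
Reactants: 11 (R)-1-(2,4-dihydroxyphenyl)-3-(3,4-dihydroxyphenyl)-2-hydroxypropan-1-one; 13 dimethylallyl diphosphate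
Product: 14 (R)-1-[2,4-dihydroxy-3-(3-methylbut-2-en-1-yl)phenyl]-3-(3,4-dihydroxyphenyl)-2-hydroxypropan-1-one (target)
Conditions: recombinant Morus alba isoliquiritigenin 3'-dimethylallyltransferase (MaIDT, microsomal fraction from a yeast expression strain), 13 (3 equiv), MgCl2 (10 mM), Tris-HCl buffer pH 7.5, sodium ascorbate, DTT, DMSO (5% v/v), degassed, 30 °C; EtOAc extraction; C18 chromatography
Reagents that add atoms: none
Why: With the diphosphate bound through a magnesium ion, the enzyme should ionise 13 to a dimethylallyl cation–diphosphate ion pair placed against the bound acceptor, C3' of ring A then attacks the primary carbon C1'', and loss of the C3' proton restores the arene (an enzymatic Friedel–Crafts alkylation). The closest known reaction type is the C3' dimethylallylation of 2',4'-dihydroxychalcones such as isoliquiritigenin by membrane-bound plant flavonoid prenyltransferases, and of hydroxylated dihydrochalcones by soluble fungal indole prenyltransferases. No ring is closed and no stereocentre is formed; the C2 carbinol inherited from danshensu should be untouched at pH 7.5 and 30 °C. The step needs selectivity for C3' over C5', over the ring B carbons and over all five oxygens, and regular rather than reverse attachment; the substrate supports this by presenting the same 2',4'-dihydroxyaryl ketone recognition element as the native chalcone acceptors, with C3' the only carbon activated by two flanking hydroxyls. Neutral water also excludes acid-induced cyclisation of the new prenyl group onto the 2'- or 4'-hydroxyl to a chroman.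

Compound list
1 | danshensu, (R)-3-(3,4-dihydroxyphenyl)-2-hydroxypropanoic acid | O=C(O)[C@H](O)Cc1ccc(O)c(O)c1 | starting material
2 | methyl (R)-3-(3,4-dihydroxyphenyl)-2-hydroxypropanoate | COC(=O)[C@H](O)Cc1ccc(O)c(O)c1 | intermediate
3 | methyl (R)-2-[(tert-butyldimethylsilyl)oxy]-3-{3,4-bis[(tert-butyldimethylsilyl)oxy]phenyl}propanoate | COC(=O)[C@H](O[Si](C)(C)C(C)(C)C)Cc1ccc(O[Si](C)(C)C(C)(C)C)c(O[Si](C)(C)C(C)(C)C)c1 | intermediate
4 | (R)-2-[(tert-butyldimethylsilyl)oxy]-3-{3,4-bis[(tert-butyldimethylsilyl)oxy]phenyl}-N-methoxy-N-methylpropanamide | CON(C)C(=O)[C@H](O[Si](C)(C)C(C)(C)C)Cc1ccc(O[Si](C)(C)C(C)(C)C)c(O[Si](C)(C)C(C)(C)C)c1 | intermediate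
5 | 4-bromoresorcinol (4-bromobenzene-1,3-diol) | Oc1ccc(Br)c(O)c1 | starting material
6 | 2,4-bis(benzyloxy)-1-bromobenzene | Brc1ccc(OCc2ccccc2)cc1OCc1ccccc1 | intermediate
7 | 2,4-bis(benzyloxy)phenyllithium (not isolated) | [Li]c1ccc(OCc2ccccc2)cc1OCc1ccccc1 | intermediate
8 | lithium (2R)-1-[2,4-bis(benzyloxy)phenyl]-2-[(tert-butyldimethylsilyl)oxy]-3-{3,4-bis[(tert-butyldimethylsilyl)oxy]phenyl}-1-[methoxy(methyl)amino]propan-1-olate, either configuration at C1 (not isolated) | CON(C)C(O[Li])(c1ccc(OCc2ccccc2)cc1OCc1ccccc1)[C@H](O[Si](C)(C)C(C)(C)C)Cc1ccc(O[Si](C)(C)C(C)(C)C)c(O[Si](C)(C)C(C)(C)C)c1 | intermediate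
9 | (R)-1-[2,4-bis(benzyloxy)phenyl]-2-[(tert-butyldimethylsilyl)oxy]-3-{3,4-bis[(tert-butyldimethylsilyl)oxy]phenyl}propan-1-one | O=C(c1ccc(OCc2ccccc2)cc1OCc1ccccc1)[C@H](O[Si](C)(C)C(C)(C)C)Cc1ccc(O[Si](C)(C)C(C)(C)C)c(O[Si](C)(C)C(C)(C)C)c1 | intermediate
10 | (R)-1-[2,4-bis(benzyloxy)phenyl]-3-(3,4-dihydroxyphenyl)-2-hydroxypropan-1-one | O=C(c1ccc(OCc2ccccc2)cc1OCc1ccccc1)[C@H](O)Cc1ccc(O)c(O)c1 | intermediate
11 | (R)-1-(2,4-dihydroxyphenyl)-3-(3,4-dihydroxyphenyl)-2-hydroxypropan-1-one | O=C(c1ccc(O)cc1O)[C@H](O)Cc1ccc(O)c(O)c1 | intermediate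
12 | prenyl bromide (1-bromo-3-methylbut-2-ene) | CC(C)=CCBr | starting material
13 | dimethylallyl diphosphate (handled as the triammonium salt) | CC(C)=CCOP(=O)(O)OP(=O)(O)O | intermediate
14 | (R)-1-[2,4-dihydroxy-3-(3-methylbut-2-en-1-yl)phenyl]-3-(3,4-dihydroxyphenyl)-2-hydroxypropan-1-one | CC(C)=CCc1c(O)ccc(C(=O)[C@H](O)Cc2ccc(O)c(O)c2)c1O | target

Total step count: 9
Longest linear sequence: 7 steps (steps 1, 2, 3, 5, 6, 7 and 9, from danshensu 1)

Steps most likely to fail

Step 9. The enzyme may not turn over the acceptor, because the sp3 carbinol at C2 replaces the planar enone of the native chalcones and may prevent productive binding. Prenyl transfer could also drift to C5' or ring B, and the catechol could oxidise during a long incubation. Screening related enzymes (the Cudrania and Sophora chalcone prenyltransferases, soluble fungal AnaPT) is the first response, but the fallback is chemical and installs the prenyl group before the ketone is formed. It sets out from Weinreb amide 4 and returns to the route at target 14. Resorcinol is converted with MOMCl and i-Pr2NEt into 1,3-bis(methoxymethoxy)benzene F1. Directed lithiation at C2 between the two acetal oxygens (n-BuLi, THF, 0 °C), transmetalation with CuBr·SMe2 and alkylation with prenyl bromide 12 should give 1,3-bis(methoxymethoxy)-2-(3-methylbut-2-en-1-yl)benzene F2. Bromination with NBS in MeCN at 0 °C, ortho and para to the acetal oxygens, should give 1-bromo-2,4-bis(methoxymethoxy)-3-(3-methylbut-2-en-1-yl)benzene F3. Bromine–lithium exchange (n-BuLi, THF, −78 °C) and addition to 4, as in step 5, should give (R)-1-[2,4-bis(methoxymethoxy)-3-(3-methylbut-2-en-1-yl)phenyl]-2-[(tert-butyldimethylsilyl)oxy]-3-{3,4-bis[(tert-butyldimethylsilyl)oxy]phenyl}propan-1-one F4. HF·pyridine then removes the three silyl groups to give (R)-1-[2,4-bis(methoxymethoxy)-3-(3-methylbut-2-en-1-yl)phenyl]-3-(3,4-dihydroxyphenyl)-2-hydroxypropan-1-one F5. Brief treatment with dilute HCl in MeOH at 0 to 20 °C, stopped at full conversion before the prenyl group can cyclise onto a free hydroxyl, should give 14.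

Step 5. The bromine–lithium exchange may be incomplete, or the aryllithium may act as a base and remove the C2 hydrogen of the hindered amide, returning partly epimerised amide in place of ketone. The fallback replaces acyl substitution by aldehyde addition and oxidation; it sets out from Weinreb amide 4 and returns at ketone 9. DIBAL-H in THF at −78 °C should reduce 4 to (R)-2-[(tert-butyldimethylsilyl)oxy]-3-{3,4-bis[(tert-butyldimethylsilyl)oxy]phenyl}propanal F6, used crude. Addition of aryllithium 7 at −78 °C should give (1RS,2R)-1-[2,4-bis(benzyloxy)phenyl]-2-[(tert-butyldimethylsilyl)oxy]-3-{3,4-bis[(tert-butyldimethylsilyl)oxy]phenyl}propan-1-ol F7 as a mixture of C1 epimers. Dess–Martin periodinane with NaHCO3 in CH2Cl2 then oxidises the carbinol to 9, which removes the C1 stereocentre.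

Step 7. The aryl ketone may be over-reduced to the benzylic alcohol or methylene before both benzyl ethers are cleaved, or debenzylation may stall on a catalyst poisoned by the catechol. The fallback is a non-reductive cleavage: from 10, BCl3 with pentamethylbenzene as benzyl-cation scavenger in CH2Cl2 at −78 °C, followed by a methanol quench, should give 11 directly, with no new isolated compound.

Further compounds
F1 | step 9 | 1,3-bis(methoxymethoxy)benzene | COCOc1cccc(OCOC)c1
F2 | step 9 | 1,3-bis(methoxymethoxy)-2-(3-methylbut-2-en-1-yl)benzene | COCOc1cccc(OCOC)c1CC=C(C)C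
F3 | step 9 | 1-bromo-2,4-bis(methoxymethoxy)-3-(3-methylbut-2-en-1-yl)benzene | COCOc1ccc(Br)c(OCOC)c1CC=C(C)C
F4 | step 9 | (R)-1-[2,4-bis(methoxymethoxy)-3-(3-methylbut-2-en-1-yl)phenyl]-2-[(tert-butyldimethylsilyl)oxy]-3-{3,4-bis[(tert-butyldimethylsilyl)oxy]phenyl}propan-1-one | CC(C)=CCc1c(OCOC)ccc(C(=O)[C@H](O[Si](C)(C)C(C)(C)C)Cc2ccc(O[Si](C)(C)C(C)(C)C)c(O[Si](C)(C)C(C)(C)C)c2)c1OCOC
F5 | step 9 | (R)-1-[2,4-bis(methoxymethoxy)-3-(3-methylbut-2-en-1-yl)phenyl]-3-(3,4-dihydroxyphenyl)-2-hydroxypropan-1-one | CC(C)=CCc1c(OCOC)ccc(C(=O)[C@H](O)Cc2ccc(O)c(O)c2)c1OCOC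
F6 | step 5 | (R)-2-[(tert-butyldimethylsilyl)oxy]-3-{3,4-bis[(tert-butyldimethylsilyl)oxy]phenyl}propanal | O=C[C@H](O[Si](C)(C)C(C)(C)C)Cc1ccc(O[Si](C)(C)C(C)(C)C)c(O[Si](C)(C)C(C)(C)C)c1
F7 | step 5 | (1RS,2R)-1-[2,4-bis(benzyloxy)phenyl]-2-[(tert-butyldimethylsilyl)oxy]-3-{3,4-bis[(tert-butyldimethylsilyl)oxy]phenyl}propan-1-ol | OC(c1ccc(OCc2ccccc2)cc1OCc1ccccc1)[C@H](O[Si](C)(C)C(C)(C)C)Cc1ccc(O[Si](C)(C)C(C)(C)C)c(O[Si](C)(C)C(C)(C)C)c1
F0 | step 7 | none | none
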